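**A leftover first.** The leftover I went to first in your midnight run was the over-reaction product at 3.00 min, 6% of the charge, as a measure of what target loses. You asked for a quick number, and your hunch was that the closed flask maple, run for 5.0 min, would beat the tank oak, with 5.0 min on average. I reckoned it through for myself.

| flask | starting material | remark | time |
|---|---|---|---|
| midnight | 10 mM | run made earlier |  |
| spring | 5 mM | run made earlier |  |
| oak | 10 mM | a single well-mixed tank run continuously and read at steady state, 5.0 min in it on average |  |
| maple | 10 mM | everything together in a closed stirred flask, run for 5.0 min | 5.0 min |
| larch | 10 mM | one stirred flow tank at steady state, fed with the mixture as stated, mean residence time 25.0 min |  |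

midnight run (percent of the starting material charged)

| time / min | target / % | over-reaction product / % |
|---|---|---|
| 0.250 | 0 | 0 |
| 0.417 | 2 | 1 |
| 0.667 | 2 | 0 |
| 1.00 | 4 | 2 |
| 2.00 | 11 | 2 |
| 3.00 | 19 | 6 |

spring run (percent of the starting material charged)

| time / s | target / % | over-reaction product / % |
|---|---|---|
| 10.0 | 2 | 0 |
| 15.0 | 1 | 2 |
| 20.0 | 0 | 0 |
| 25.0 | 4 | 0 |
| 30.0 | 3 | 0 |

(each reading ± 1.5 percentage points)

- the stated concentrations are those of everything mixed, before any reaction; amounts are the same in each set-up
- the numbers in the tables scatter by 1.5 percentage points (one standard deviation)
- the earlier runs were made in a closed, stirred flask

1. the set-up with the highest share of target in all that became target or over-reaction product, at the outlet or at the end ("none" if the first two lie within 2 percentage points) (oak / maple / larch / none)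
2. share of target in all that became target or over-reaction product, at the outlet or at the end, oak
3. share of target in all that became target or over-reaction product, at the outlet or at the end, maple
4. share of target in all that became target or over-reaction product, at the outlet or at the end, larch

**Loss constant.** Product came after target, so I took target to over-reaction product as a first-order step, whose product is a constant times target summed over time. I replaced the target curve up to 3.00 min by its trapezoid mean, 8.17%. Product divided by mean target and time gave the loss constant kL = 0.245 min⁻¹. The first triangle of that mean holds 0.67 percentage points, a smaller relative doubt than the scatter, which is a quarter of the product reading.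

**Tank and flask.** In a steady tank the mean target is the outlet target, so product over target is kL times τ, the mean residence time, and the share of target (the selectivity) is 1/(1+kLτ). That gave me 45.0% for oak and 14.0% for larch. In the closed midnight flask the mean lay below the last reading, their ratio being 0.430. Carried to maple, it gave 65.5%, more than oak.

**The forecast.** It named maple, with oak 46%, maple 60% and larch 15%: “The flask wins.” It stood 1 point above me on oak and 5.5 points below me on maple.

    starting material → intermediate A (k = 0.0120 s⁻¹)
    intermediate A → target (k = 0.00350 s⁻¹)
    starting material → intermediate B (k = 0.00240 s⁻¹)
    intermediate B ⇌ intermediate C (K = 25.0, k = 0.00440 s⁻¹)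
    intermediate B ⇌ intermediate A (K = 2.10, k = 0.0200 s⁻¹)
    target → over-reaction product (k = 0.00380 s⁻¹)

**What ran.** Maple came first at 60.2%, with oak at 46.7% and larch at 14.9%; kL had given 45.0% for oak and, at 25.0 min, 14.0% for larch. In maple, starting material was down to 1.33% at the end with target at 22.7%, while target went on to over-reaction product with a half-life of 3.0 min by that step alone. In larch, at the outlet, starting material stood at 4.42%, intermediate A at 10.7% and intermediate B at 4.65%.

The data stem from a simulated flask with made-up constants, noise included.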